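(The readings were computed for an exercise; the scatter is artificial.)

We judge this flask by one number, κ: the rate at which D appears divided by the X present. Time drops out of that quotient, so a late amount of X can be reckoned from the rate of D at that moment.

| flask | E | remark | time |
|---|---|---|---|
| autumn | 0.050 M | run made earlier |  |
| spring | 0.075 M | run made earlier |  |
| flask | 0.10 M |  | 2.5 d |

| run | time / h | X / % | D / % |
|---|---|---|---|
| autumn | 4.00 | 1.9 | 2.7 |
| autumn | 6.00 | 2.1 | 2.3 |
| autumn | 8.00 | 0 | 3.6 |
| autumn | 15.0 | 3.6 | 8.8 |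
| autumn | 20.0 | 3.0 | 13.5 |
| autumn | 30.0 | 1.2 | 19.9 |
| autumn | 50.0 | 2.4 | 33.1 |
| spring | 6.00 | 3.3 | 2.2 |
| spring | 15.0 | 5.1 | 7.1 |
| spring | 20.0 | 4.1 | 12.3 |
| spring | 30.0 | 1.0 | 19.0 |
| spring | 40.0 | 4.3 | 23.8 |
| spring | 50.0 | 3.5 | 30.6 |

(scatter of a reading: 1 percentage point)

* ratio of X to D at 2.0 h
* ratio of X to D at 10 h
* ratio of X to D at 2.5 d
* which of X and D there is more of at 2.5 d

- what was read earlier has a scatter of 1 percentage point, one standard deviation

From 15.0 h to 50.0 h, D gains 0.00694 h⁻¹ of the charge in the autumn run and 0.00671 h⁻¹ in the spring run. The spring charge is 1.50 times the autumn one, but the two rates stand at a ratio of 0.967, so we read the percentages as first-order behaviour and carry them to the flask. Over those hours X averages 3.13 %, which gives κ = 0.218 h⁻¹, our first-order constant for D made per X present.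

Our own reckoning uses rates. Averaged over both runs, D gains 0.00767 h⁻¹ from 15.0 h to 30.0 h. From 30.0 h to 50.0 h it gains 0.00620 h⁻¹, a slowing by a factor of 0.809, which is a reading and carries the scatter of the readings. We assume the same factor once more, which gives 0.00501 h⁻¹ from 50.0 h to 2.5 d, so we estimate that D in the flask ends near 36.9 % and X near 2.30 %. On this estimate D leads in the flask, at a ratio of 0.0624.

The forecast reads “E → X → D, with X a steady-state intermediate” and gives 6, 1.1 and 0.08, with D ahead; its last ratio lies above ours.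

The flask gives 5.34, 0.724 and 0.0723, with D ahead at 35.3 % against 2.55 % of X.

    E ⇌ J (K = 0.420, k = 0.103 h⁻¹)
    E ⇌ L (K = 0.317, k = 0.793 h⁻¹)
    L ⇌ X (K = 2.57, k = 0.0477 h⁻¹)
    X → D (k = 0.197 h⁻¹)

X and D stand level at 0.324 d, earlier than 10 h. With X in the flask at 2.55 % after 2.50 d, κ gives D forming at 0.00556 h⁻¹ of the charge at that time. In the neighbouring flask charged with 0.025 M, X ends at 2.55 %, so κ gives 0.00556 h⁻¹ there. The computed ratio in that neighbour is 0.0723.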